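**Plan**

- Retrosynthesis: the two aryl–CH2 bonds of the methylene bridge are cut first (C8 of the chromanone, C5 of the acylphenol ring A), giving a 5,7-dihydroxychromanone, a one-carbon iminium unit and an acylphenol. The chromanone is then cut at the ring bond O1–C2 together with the aryl–carbonyl bond C4a–C4, and ring A at its aryl–carbonyl bond.
- Enabling feature: in the chromanone, O1 on C8a is ortho to C4a, which carries the C4 carbonyl, and C2 is the dimethyl-bearing β-carbon of a 3-methylbut-2-enoyl unit. O1 and C2 are therefore 1,5-related and can close pyranone ring C by a 6-endo oxa-Michael addition. The C6 methyl is para to O1 and flanked by O5 and O7, so benzo ring B, stripped of acyl and bridge, is a mirror-symmetric phenol with one free OH and one kind of ring C–H; ring A has the same pattern.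
- Forward: C–H borylation/oxidation of 2,6-dimethoxytoluene gives 3,5-dimethoxy-4-methylphenol, the source of both aromatic rings. Ring C arises in step 2 (acylation, then O1–C2 closure), followed by O-demethylation and aminomethylation at C8. Ring A arises by acylation of the same phenol and chelation-controlled mono-demethylation. The halves are joined last through an ortho-quinone methide.
- Stereochemistry: the only stereocenter (R, α to the ketone of the 2-methylbutanoyl chain) comes from (R)-2-methylbutanoic acid and is carried through acylation, demethylation and coupling under non-enolising conditions.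

Key step: step 2

Assumption: (R)-2-methylbutanoic acid of high enantiomeric purity is taken as a purchasable starting material.

**Route**

Step 1
Reactants: 1 2,6-dimethoxytoluene
Product: 3 3,5-dimethoxy-4-methylphenol, via arylboronate 2 (not isolated)
Conditions: [Ir(OMe)(cod)]2 (1.5 mol %), 4,4'-di-tert-butyl-2,2'-bipyridine (3 mol %), B2pin2 (1.0 equiv), THF, 80 °C; then KHSO5 (as Oxone), acetone/H2O, rt
Reagents that add atoms: bis(pinacolato)diboron, CC1(C)OB(OC1(C)C)B1OC(C)(C)C(C)(C)O1 (boryl group of 2); potassium peroxymonosulfate KHSO5, [K+].[O-]S(=O)(=O)OO (phenol oxygen of 3)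
Why: Iridium-catalysed aromatic C–H borylation is governed by sterics and should take the only ring C–H of 1 without an ortho substituent (C4, para to the methyl group), and KHSO5 then converts the C–B bond into C–OH at the same carbon (one-pot C–H borylation/oxidation).

Step 2
Reactants: 3 3,5-dimethoxy-4-methylphenol; 4 3-methylbut-2-enoic acid
Product: 6 5,7-dimethoxy-2,2,6-trimethylchroman-4-one, via open enone 5 (not isolated)
Conditions: 4 (1.2 equiv), P2O5/MeSO3H (about 1:10 w/w), 70 °C
Reagents that add atoms: none
Why: In P2O5/MeSO3H acid 4 is turned into a mixed anhydride/acylium ion that acylates 3 at the carbon ortho to the free OH (Friedel–Crafts acylation) to give enone 5; protonation of the enone makes its dimethyl-bearing β-carbon electrophilic and the neighbouring phenolic oxygen adds to it, forming the O1–C2 bond (intramolecular oxa-Michael addition). The closest known reaction type is the acid-mediated annulation of phenols with 3-methylbut-2-enoic acid to 2,2-dimethylchroman-4-ones. Pyranone ring C closes in the 6-endo-trig mode. No stereocenter is formed, because C2 carries two methyl groups. The step needs site selectivity (which carbon is acylated and which oxygen closes the ring) and chemoselectivity (acylation instead of conjugate C-alkylation, which would lead to a dihydrocoumarin). The mirror plane of 3 makes both ring C–H equivalent, the only free OH is the one para to the methyl group while the two flanking oxygens are methyl ethers that are stable in this medium, so only the 6-methyl isomer with C8–H free can form, and the dehydrating medium favours the acylium pathway.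

Step 3
Reactants: 6 5,7-dimethoxy-2,2,6-trimethylchroman-4-one
Product: 7 5,7-dihydroxy-2,2,6-trimethylchroman-4-one
Conditions: BBr3 (4 equiv), CH2Cl2, −78 °C → rt; ice/H2O quench
Reagents that add atoms: none
Why: BBr3 binds the ether oxygens and bromide removes the methyl groups by SN2 (Lewis-acid ether cleavage); the 5-OMe is activated by chelation to the C4 carbonyl and the 7-OMe is twisted by the 6-methyl group, whereas O1 is a vinylogous ester oxygen shielded by the gem-dimethyl carbon and should stay bound, so the regiochemistry fixed in step 2 is kept.

Step 4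
Reactants: 7 5,7-dihydroxy-2,2,6-trimethylchroman-4-one; 8 N,N-dimethylmethylideneammonium iodide
Product: 9 8-[(dimethylamino)methyl]-5,7-dihydroxy-2,2,6-trimethylchroman-4-one
Conditions: 8 (1.1 equiv), CH2Cl2/MeCN, 0 °C → rt; aq. NaHCO3 work-up
Reagents that add atoms: none
Why: Electrophilic aminomethylation by the preformed iminium ion (Mannich reaction) should occur at C8, the only unsubstituted ring carbon of 7 and ortho to the 7-OH and para to the 5-OH; at room temperature the benzylic amine does not yet lose amine, so no bis-chromanylmethane should form.

Step 5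
Reactants: 10 (R)-2-methylbutanoic acid; 3 3,5-dimethoxy-4-methylphenol
Product: 12 (2R)-1-(6-hydroxy-2,4-dimethoxy-3-methylphenyl)-2-methylbutan-1-one, via acid chloride 11 (not isolated)
Conditions: (COCl)2, cat. DMF, CH2Cl2, 0 °C → rt; then 3, AlCl3 (2.2 equiv), CH2Cl2, −20 → 0 °C; aq. HCl work-up
Reagents that add atoms: oxalyl chloride, O=C(Cl)C(=O)Cl (chlorine of intermediate 11; no atom of it remains in 12)
Why: Friedel–Crafts acylation of the aluminium phenoxide of 3 takes place at the one kind of ring C–H it has (ortho to OH), and since the acid chloride is made without base (no ketene) and the acylation is run cold, the R configuration of 10 should be carried into 12 unchanged.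

Step 6
Reactants: 12 (2R)-1-(6-hydroxy-2,4-dimethoxy-3-methylphenyl)-2-methylbutan-1-one
Product: 13 (2R)-1-(2,6-dihydroxy-4-methoxy-3-methylphenyl)-2-methylbutan-1-one
Conditions: BCl3 (3 equiv), CH2Cl2, −78 → 0 °C; H2O quench
Reagents that add atoms: none
Why: BCl3 selectively cleaves the methyl ether that is ortho to the ketone and flanked on both sides (chelation-assisted Lewis-acid dealkylation), while the 4-OMe, which is neither next to the carbonyl nor doubly flanked, stays; at 0 °C or below the boron-chelated ketone should not enolise, so the stereocenter is kept.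

Step 7
Reactants: 9 8-[(dimethylamino)methyl]-5,7-dihydroxy-2,2,6-trimethylchroman-4-one; 13 (2R)-1-(2,6-dihydroxy-4-methoxy-3-methylphenyl)-2-methylbutan-1-one
Product: 15 the target (2R)-1-{3-[(5,7-dihydroxy-2,2,6-trimethyl-4-oxochroman-8-yl)methyl]-2,6-dihydroxy-4-methoxy-5-methylphenyl}-2-methylbutan-1-one, via quinone methide 14 (not isolated)
Conditions: 13 (1.2 equiv), 1,4-dioxane, 90 °C, argon purge
Reagents that add atoms: none
Why: On heating, the ortho-hydroxybenzylamine 9 loses dimethylamine to give ortho-quinone methide 14, which is attacked in a conjugate addition by C5 of 13 (its only unsubstituted ring carbon, ortho and para to hydroxyls), and rearomatisation gives the diarylmethane (Mannich-base route to unsymmetrical methylene-bridged acylphloroglucinols); the neutral medium should leave the α-stereocenter and the chromanone ring untouched.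

**Compound list**

1 | 2,6-dimethoxytoluene | COc1cccc(OC)c1C | starting material
2 | 2-(3,5-dimethoxy-4-methylphenyl)-4,4,5,5-tetramethyl-1,3,2-dioxaborolane | COc1cc(B2OC(C)(C)C(C)(C)O2)cc(OC)c1C | intermediate
3 | 3,5-dimethoxy-4-methylphenol | COc1cc(O)cc(OC)c1C | intermediate
4 | 3-methylbut-2-enoic acid | CC(C)=CC(=O)O | starting material
5 | 1-(6-hydroxy-2,4-dimethoxy-3-methylphenyl)-3-methylbut-2-en-1-one | CC(C)=CC(=O)c1c(O)cc(OC)c(C)c1OC | intermediate
6 | 5,7-dimethoxy-2,2,6-trimethylchroman-4-one | COc1cc2OC(C)(C)CC(=O)c2c(OC)c1C | intermediate
7 | 5,7-dihydroxy-2,2,6-trimethylchroman-4-one | Cc1c(O)cc2OC(C)(C)CC(=O)c2c1O | intermediate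
8 | N,N-dimethylmethylideneammonium iodide | C=[N+](C)C.[I-] | starting material
9 | 8-[(dimethylamino)methyl]-5,7-dihydroxy-2,2,6-trimethylchroman-4-one | CN(C)Cc1c(O)c(C)c(O)c2C(=O)CC(C)(C)Oc12 | intermediate
10 | (R)-2-methylbutanoic acid | CC[C@@H](C)C(=O)O | starting material
11 | (R)-2-methylbutanoyl chloride | CC[C@@H](C)C(=O)Cl | intermediate
12 | (2R)-1-(6-hydroxy-2,4-dimethoxy-3-methylphenyl)-2-methylbutan-1-one | CC[C@@H](C)C(=O)c1c(O)cc(OC)c(C)c1OC | intermediate
13 | (2R)-1-(2,6-dihydroxy-4-methoxy-3-methylphenyl)-2-methylbutan-1-one | CC[C@@H](C)C(=O)c1c(O)cc(OC)c(C)c1O | intermediate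
14 | 5-hydroxy-2,2,6-trimethyl-8-methylidene-2,3-dihydrochromene-4,7-dione (ortho-quinone methide) | C=C1C(=O)C(C)=C(O)C2=C1OC(C)(C)CC2=O | intermediate
15 | (2R)-1-{3-[(5,7-dihydroxy-2,2,6-trimethyl-4-oxochroman-8-yl)methyl]-2,6-dihydroxy-4-methoxy-5-methylphenyl}-2-methylbutan-1-one | CC[C@@H](C)C(=O)c1c(O)c(C)c(OC)c(Cc2c(O)c(C)c(O)c3c2OC(C)(C)CC3=O)c1O | target

**Step count and risks**

Total step count: 7. Longest linear sequence: 5 steps (steps 1, 2, 3, 4, 7); the ring A branch (steps 1, 5, 6, 7) has 4.

Steps most likely to fail:

Step 7. The hetero-coupling may lose selectivity by exchange of the benzylic unit between rings (ipso attack giving symmetric dimers), by self-condensation of the quinone methide, or by slow epimerisation α to the ketone on prolonged heating with amine. The fallback reverses the roles of the partners and generates the quinone methide at room temperature. It sets out from 13 (with 7 as partner) and comes back at 15. 13 is aminomethylated with 8 as in step 4 to (2R)-1-{3-[(dimethylamino)methyl]-2,6-dihydroxy-4-methoxy-5-methylphenyl}-2-methylbutan-1-one F1. F1 is quaternised with MeI in acetone to 1-{2,4-dihydroxy-6-methoxy-5-methyl-3-[(2R)-2-methylbutanoyl]phenyl}-N,N,N-trimethylmethanaminium iodide F2. F2 and chromanone 7 are stirred with NaHCO3 in MeCN/H2O at rt; loss of trimethylamine gives the quinone methide of ring A, which C8 of 7 should trap to give 15.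

Step 3. The second (7-O) methyl ether may be cleaved incompletely, or the Lewis acid may open the pyranone ring, and re-closure on the other oxygen would scramble the position of the methyl group. The fallback separates the two dealkylations and does the second without Lewis acid. It sets out from 6 and comes back at 7. BCl3 (CH2Cl2, −78 → 0 °C) should remove only the chelated 5-O-methyl group and give 5-hydroxy-7-methoxy-2,2,6-trimethylchroman-4-one F3. The 7-O-methyl group of F3 is then removed by SN2 attack of NaSEt in DMF at 110 °C; the 5-phenoxide formed under these conditions should disfavour enolisation and ring opening, and acidic work-up gives 7.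

Step 5. Enantiomeric purity may erode through ketene or enol formation from the acid chloride or acylium ion, and O-acylation without rearrangement may compete; the purity of 12 and 13 should be checked by chiral HPLC. The fallback forms the aryl ketone by an organolithium addition under non-acidic conditions. It sets out from 3 and 10 and comes back at 12. 3 is protected (MeOCH2Cl, i-Pr2NEt, CH2Cl2) as 1,3-dimethoxy-5-(methoxymethoxy)-2-methylbenzene F4. 10 is converted with carbonyldiimidazole and MeNHOMe·HCl into (2R)-N-methoxy-N,2-dimethylbutanamide F5. F4 is lithiated with n-BuLi (THF, 0 °C) between the two directing oxygens (both ring C–H are equivalent) and added to F5 at −78 °C; the chelated tetrahedral intermediate should give, on quench, (2R)-1-[2,4-dimethoxy-6-(methoxymethoxy)-3-methylphenyl]-2-methylbutan-1-one F6. HCl in MeOH at rt removes the acetal and returns 12.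

Further compounds
F1 | step 7 | (2R)-1-{3-[(dimethylamino)methyl]-2,6-dihydroxy-4-methoxy-5-methylphenyl}-2-methylbutan-1-one | CC[C@@H](C)C(=O)c1c(O)c(C)c(OC)c(CN(C)C)c1O
F2 | step 7 | 1-{2,4-dihydroxy-6-methoxy-5-methyl-3-[(2R)-2-methylbutanoyl]phenyl}-N,N,N-trimethylmethanaminium iodide | CC[C@@H](C)C(=O)c1c(O)c(C)c(OC)c(C[N+](C)(C)C)c1O.[I-]
F3 | step 3 | 5-hydroxy-7-methoxy-2,2,6-trimethylchroman-4-one | COc1cc2OC(C)(C)CC(=O)c2c(O)c1C
F4 | step 5 | 1,3-dimethoxy-5-(methoxymethoxy)-2-methylbenzene | COCOc1cc(OC)c(C)c(OC)c1
F5 | step 5 | (2R)-N-methoxy-N,2-dimethylbutanamide | CC[C@@H](C)C(=O)N(C)OC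
F6 | step 5 | (2R)-1-[2,4-dimethoxy-6-(methoxymethoxy)-3-methylphenyl]-2-methylbutan-1-one | CC[C@@H](C)C(=O)c1c(OCOC)cc(OC)c(C)c1OC
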